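**Plan**

- Retrosynthetic cuts, in order: the two O‑benzyl bonds and the C5 O‑methyl bond (late unmasking), the O–CH3 bond at C3, the C3–C4 bond of ring C, the O1–C2 ether bond, and the formyl carbon on ring A.
- Feature used: in ring C the carbinol carbon C3 sits next to the ketone carbon C4. Once C3–C4 is opened, C2 (flanked by O1 and the ring B aryl group) is the acidic α‑carbon of an aldehyde and can epimerize while the ring closes.
- Forward: rings A and B are bought as benzaldehydes, joined through O1–C2 as a racemic ether and oxidised to a dialdehyde; ring C then closes through C3–C4, followed by three finishing steps.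
- Stereochemistry: C2 comes from a dynamic kinetic resolution by a chiral triazolylidene carbene during ring closure. C3 is set in the same step as the 2,3‑trans isomer, which is also the more stable arrangement. No later step touches either centre.
- Numbering: chroman‑4‑one (O1, C2, C3, C4, C4a–C8a); ring A benzo, ring B 2‑aryl, ring C pyranone.

Key step: step 11

Assumption: the absolute sense of induction of the aminoindanol‑derived triazolylidene on this substrate class cannot be read from precedent. One enantiomer of the salt is expected to give the 2R series; both are commercially available, and a calibration run would settle the choice.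

**Route**

Step 1
Reactants: 1 syringaldehyde (4‑hydroxy‑3,5‑dimethoxybenzaldehyde)
Product: 2 4‑(benzyloxy)‑3,5‑dimethoxybenzaldehyde
Conditions: BnBr, K2CO3, DMF, 60 °C
Reagents that add atoms: benzyl bromide, BrCc1ccccc1
Why: Williamson etherification of the only phenol should be clean, and the benzyl group later serves as the hydrogenolysable mask of the C6 hydroxyl.

Step 2
Reactants: 2 4‑(benzyloxy)‑3,5‑dimethoxybenzaldehyde
Product: 4 4‑(benzyloxy)‑3,5‑dimethoxyphenol, via aryl formate 3 (not isolated)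
Conditions: mCPBA, CH2Cl2, rt; then K2CO3 (cat.), MeOH, rt
Reagents that add atoms: 3‑chloroperoxybenzoic acid (mCPBA), OOC(=O)c1cccc(Cl)c1
Why: Baeyer–Villiger oxidation of the electron‑rich benzaldehyde proceeds with aryl migration to the formate, and mild methanolysis then frees the symmetrical phenol without touching the benzyl ether.

Step 3
Reactants: 4 4‑(benzyloxy)‑3,5‑dimethoxyphenol
Product: 6 3‑(benzyloxy)‑6‑hydroxy‑2,4‑dimethoxybenzaldehyde, via salicyl alcohol 5 (not isolated)
Conditions: MgCl2, Et3N, (CH2O)n, MeCN, reflux; aq. HCl work‑up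
Reagents that add atoms: formaldehyde (from paraformaldehyde), C=O
Why: Magnesium‑phenoxide‑directed ortho‑formylation (Casnati–Skattebøl reaction) delivers formaldehyde only ortho to the hydroxyl, the two ortho positions being equivalent by symmetry, and a second formaldehyde oxidises the benzylic alkoxide by hydride transfer.

Step 4
Reactants: 7 3‑hydroxy‑4,5‑dimethoxybenzaldehyde
Product: 8 3‑(benzyloxy)‑4,5‑dimethoxybenzaldehyde
Conditions: BnBr, K2CO3, DMF, 60 °C
Reagents that add atoms: benzyl bromide, BrCc1ccccc1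
Why: Williamson etherification protects the ring B phenol as a benzyl ether that is removed together with the ring A benzyl group at the end.

Step 5
Reactants: 8 3‑(benzyloxy)‑4,5‑dimethoxybenzaldehyde
Product: 9 1‑(benzyloxy)‑5‑ethenyl‑2,3‑dimethoxybenzene
Conditions: Ph3PCH3Br, KOtBu, THF, 0 °C → rt
Reagents that add atoms: methyltriphenylphosphonium bromide, [Br-].C[P+](c1ccccc1)(c1ccccc1)c1ccccc1
Why: Wittig methylenation of a non‑enolizable aryl aldehyde with the unstabilised ylide is dependable and gives the styrene needed for the diol.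

Step 6
Reactants: 9 1‑(benzyloxy)‑5‑ethenyl‑2,3‑dimethoxybenzene
Product: 10 rac‑1‑[3‑(benzyloxy)‑4,5‑dimethoxyphenyl]ethane‑1,2‑diol
Conditions: K2OsO4·2H2O (cat.), NMO, acetone–H2O, rt
Reagents that add atoms: N‑methylmorpholine N‑oxide, C[N+]1([O-])CCOCC1; water, O
Why: Upjohn dihydroxylation converts the terminal styrene into the diol; no chiral ligand is used because this carbon is deliberately carried as a racemate.

Step 7
Reactants: 10 rac‑1‑[3‑(benzyloxy)‑4,5‑dimethoxyphenyl]ethane‑1,2‑diol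
Product: 11 rac‑1‑[3‑(benzyloxy)‑4,5‑dimethoxyphenyl]‑2‑[(tert‑butyldimethylsilyl)oxy]ethan‑1‑ol
Conditions: TBSCl (1.05 equiv), imidazole, CH2Cl2, 0 °C
Reagents that add atoms: tert‑butyldimethylsilyl chloride, CC(C)(C)[Si](C)(C)Cl
Why: Silylation with about one equivalent of the bulky chloride at 0 °C selects the primary over the secondary benzylic hydroxyl on steric grounds.

Step 8
Reactants: 6 3‑(benzyloxy)‑6‑hydroxy‑2,4‑dimethoxybenzaldehyde; 11 rac‑1‑[3‑(benzyloxy)‑4,5‑dimethoxyphenyl]‑2‑[(tert‑butyldimethylsilyl)oxy]ethan‑1‑ol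
Product: 12 rac‑3‑(benzyloxy)‑6‑{1‑[3‑(benzyloxy)‑4,5‑dimethoxyphenyl]‑2‑[(tert‑butyldimethylsilyl)oxy]ethoxy}‑2,4‑dimethoxybenzaldehyde
Conditions: PPh3, DIAD, THF, 0 °C → rt
Reagents that add atoms: none
Why: Mitsunobu etherification joins the acidic salicylaldehyde‑type phenol of 6 to the activated secondary benzylic carbon of 11 and so forms the future O1–C2 bond; the configuration created is irrelevant because this carbon is equilibrated in step 11.

Step 9
Reactants: 12 rac‑3‑(benzyloxy)‑6‑{1‑[3‑(benzyloxy)‑4,5‑dimethoxyphenyl]‑2‑[(tert‑butyldimethylsilyl)oxy]ethoxy}‑2,4‑dimethoxybenzaldehyde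
Product: 13 rac‑3‑(benzyloxy)‑6‑{1‑[3‑(benzyloxy)‑4,5‑dimethoxyphenyl]‑2‑hydroxyethoxy}‑2,4‑dimethoxybenzaldehyde
Conditions: HF·pyridine, pyridine, THF, 0 °C → rt
Reagents that add atoms: none
Why: Fluoride‑mediated desilylation under buffered conditions frees the primary alcohol while the aryl aldehyde, the benzylic aryl ether and the benzyl ethers are inert.

Step 10
Reactants: 13 rac‑3‑(benzyloxy)‑6‑{1‑[3‑(benzyloxy)‑4,5‑dimethoxyphenyl]‑2‑hydroxyethoxy}‑2,4‑dimethoxybenzaldehyde
Product: 14 rac‑3‑(benzyloxy)‑6‑{1‑[3‑(benzyloxy)‑4,5‑dimethoxyphenyl]‑2‑oxoethoxy}‑2,4‑dimethoxybenzaldehyde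
Conditions: Dess–Martin periodinane, pyridine, CH2Cl2, 0 °C
Reagents that add atoms: none
Why: Dess–Martin oxidation takes the primary alcohol to the aldehyde under near‑neutral conditions, which should avoid base‑induced aldol closure onto the ring A aldehyde; the labile α‑aryl‑α‑aryloxy aldehyde is passed through a short silica pad and used at once.

Step 11
Reactants: 14 rac‑3‑(benzyloxy)‑6‑{1‑[3‑(benzyloxy)‑4,5‑dimethoxyphenyl]‑2‑oxoethoxy}‑2,4‑dimethoxybenzaldehyde
Product: 15 (2R,3R)‑6‑(benzyloxy)‑2‑[3‑(benzyloxy)‑4,5‑dimethoxyphenyl]‑3‑hydroxy‑5,7‑dimethoxychroman‑4‑one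
Conditions: cis‑2‑(pentafluorophenyl)‑5a,10b‑dihydro‑4H,6H‑indeno[2,1‑b][1,2,4]triazolo[4,3‑d][1,4]oxazin‑2‑ium tetrafluoroborate (15 mol %, enantiomer giving the 2R,3R product), i‑Pr2NEt (1 equiv), degassed toluene, rt, Ar
Reagents that add atoms: none
Why: Proposed new method: the free carbene should add to the ring A formyl group, whose adduct carries the more acidic (benzylic) carbinol C–H; proton transfer then gives the enaminol, an acyl‑anion equivalent at C4, which attacks the neighbouring aliphatic aldehyde to forge C3–C4 before the carbene is released from the tetrahedral adduct. The closest known reactions are the carbene‑catalysed intramolecular crossed aldehyde–ketone benzoin that gives 3‑hydroxychroman‑4‑ones and carbene‑catalysed dynamic kinetic resolutions of α‑epimerizable aldehydes; a dialdehyde with a labile α‑stereocentre has not been closed in this way. Ring C closes in the 6‑exo‑trig mode. C2 is set by dynamic kinetic resolution: the α‑aryl‑α‑aryloxy aldehyde racemizes through its enol under the amine while the chiral enaminol consumes one enantiomer faster. C3 is set by the aldehyde face that the catalyst‑bound enaminol attacks and, being α to the new ketone, is also under thermodynamic control in favour of the diequatorial 2,3‑trans arrangement. The step needs the aryl aldehyde rather than the aliphatic one as donor; the substrate supports this because the aliphatic aldehyde is α‑branched and largely enolized (a poor donor) and the acyloin with the aryl‑conjugated C4 ketone is the more stable regioisomer, while the electron‑poor N‑pentafluorophenyl catalyst allows a weak base that keeps aldol closure slow.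

Step 12
Reactants: 15 (2R,3R)‑6‑(benzyloxy)‑2‑[3‑(benzyloxy)‑4,5‑dimethoxyphenyl]‑3‑hydroxy‑5,7‑dimethoxychroman‑4‑one
Product: 16 (2R,3R)‑6‑(benzyloxy)‑2‑[3‑(benzyloxy)‑4,5‑dimethoxyphenyl]‑3,5,7‑trimethoxychroman‑4‑one
Conditions: MeOTf, 2,6‑di‑tert‑butyl‑4‑methylpyridine, CH2Cl2, 0 °C → rt
Reagents that add atoms: methyl trifluoromethanesulfonate, COS(=O)(=O)C(F)(F)F
Why: O‑Methylation with a strong electrophile and a non‑nucleophilic hindered pyridine as acid scavenger etherifies the secondary hydroxyl without forming the C3 enolate, so neither β‑elimination of O1 nor epimerization at C2 or C3 should occur.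

Step 13
Reactants: 16 (2R,3R)‑6‑(benzyloxy)‑2‑[3‑(benzyloxy)‑4,5‑dimethoxyphenyl]‑3,5,7‑trimethoxychroman‑4‑one
Product: 17 (2R,3R)‑6‑(benzyloxy)‑2‑[3‑(benzyloxy)‑4,5‑dimethoxyphenyl]‑5‑hydroxy‑3,7‑dimethoxychroman‑4‑one
Conditions: MgI2·OEt2, toluene–Et2O, 60 °C; then H2O
Reagents that add atoms: none
Why: Chelation‑controlled demethylation: MgI2 binds between the C4 carbonyl and the peri C5 methoxy oxygen and iodide removes that methyl group, because only there is a chelated aryloxide the leaving group; the C3 methyl ether would have to release an alkoxide and should survive, as should the remote ethers.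

Step 14
Reactants: 17 (2R,3R)‑6‑(benzyloxy)‑2‑[3‑(benzyloxy)‑4,5‑dimethoxyphenyl]‑5‑hydroxy‑3,7‑dimethoxychroman‑4‑one
Product: 18 (2R,3R)‑5,6‑dihydroxy‑2‑(3‑hydroxy‑4,5‑dimethoxyphenyl)‑3,7‑dimethoxychroman‑4‑one (CNP0075601.1)
Conditions: H2 (1 atm), Pd/C, EtOAc–MeOH, rt
Reagents that add atoms: none
Why: Catalytic hydrogenolysis cleaves both aryl benzyl ethers under neutral conditions that should leave the hydrogen‑bonded C4 ketone, the C2 ring ether and both stereocentres untouched.

**Compound list**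

1 | syringaldehyde (4‑hydroxy‑3,5‑dimethoxybenzaldehyde) | COc1cc(C=O)cc(OC)c1O | starting material
2 | 4‑(benzyloxy)‑3,5‑dimethoxybenzaldehyde | COc1cc(C=O)cc(OC)c1OCc1ccccc1 | intermediate
3 | 4‑(benzyloxy)‑3,5‑dimethoxyphenyl formate (aryl formate, not isolated) | COc1cc(OC=O)cc(OC)c1OCc1ccccc1 | intermediate
4 | 4‑(benzyloxy)‑3,5‑dimethoxyphenol | COc1cc(O)cc(OC)c1OCc1ccccc1 | intermediate
5 | 4‑(benzyloxy)‑2‑(hydroxymethyl)‑3,5‑dimethoxyphenol (salicyl alcohol, not isolated) | OCc1c(O)cc(OC)c(OCc2ccccc2)c1OC | intermediate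
6 | 3‑(benzyloxy)‑6‑hydroxy‑2,4‑dimethoxybenzaldehyde | O=Cc1c(O)cc(OC)c(OCc2ccccc2)c1OC | intermediate
7 | 3‑hydroxy‑4,5‑dimethoxybenzaldehyde | COc1cc(C=O)cc(O)c1OC | starting material
8 | 3‑(benzyloxy)‑4,5‑dimethoxybenzaldehyde | COc1cc(C=O)cc(OCc2ccccc2)c1OC | intermediate
9 | 1‑(benzyloxy)‑5‑ethenyl‑2,3‑dimethoxybenzene | C=Cc1cc(OC)c(OC)c(OCc2ccccc2)c1 | intermediate
10 | rac‑1‑[3‑(benzyloxy)‑4,5‑dimethoxyphenyl]ethane‑1,2‑diol | OCC(O)c1cc(OC)c(OC)c(OCc2ccccc2)c1 | intermediate
11 | rac‑1‑[3‑(benzyloxy)‑4,5‑dimethoxyphenyl]‑2‑[(tert‑butyldimethylsilyl)oxy]ethan‑1‑ol | CC(C)(C)[Si](C)(C)OCC(O)c1cc(OC)c(OC)c(OCc2ccccc2)c1 | intermediate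
12 | rac‑3‑(benzyloxy)‑6‑{1‑[3‑(benzyloxy)‑4,5‑dimethoxyphenyl]‑2‑[(tert‑butyldimethylsilyl)oxy]ethoxy}‑2,4‑dimethoxybenzaldehyde | O=Cc1c(OC(CO[Si](C)(C)C(C)(C)C)c2cc(OCc3ccccc3)c(OC)c(OC)c2)cc(OC)c(OCc2ccccc2)c1OC | intermediate
13 | rac‑3‑(benzyloxy)‑6‑{1‑[3‑(benzyloxy)‑4,5‑dimethoxyphenyl]‑2‑hydroxyethoxy}‑2,4‑dimethoxybenzaldehyde | O=Cc1c(OC(CO)c2cc(OCc3ccccc3)c(OC)c(OC)c2)cc(OC)c(OCc2ccccc2)c1OC | intermediate
14 | rac‑3‑(benzyloxy)‑6‑{1‑[3‑(benzyloxy)‑4,5‑dimethoxyphenyl]‑2‑oxoethoxy}‑2,4‑dimethoxybenzaldehyde (C2 labile, no descriptor) | O=Cc1c(OC(C=O)c2cc(OCc3ccccc3)c(OC)c(OC)c2)cc(OC)c(OCc2ccccc2)c1OC | intermediate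
15 | (2R,3R)‑6‑(benzyloxy)‑2‑[3‑(benzyloxy)‑4,5‑dimethoxyphenyl]‑3‑hydroxy‑5,7‑dimethoxychroman‑4‑one | COc1cc2c(c(OC)c1OCc1ccccc1)C(=O)[C@H](O)[C@@H](c1cc(OCc3ccccc3)c(OC)c(OC)c1)O2 | intermediate
16 | (2R,3R)‑6‑(benzyloxy)‑2‑[3‑(benzyloxy)‑4,5‑dimethoxyphenyl]‑3,5,7‑trimethoxychroman‑4‑one | COc1cc2c(c(OC)c1OCc1ccccc1)C(=O)[C@H](OC)[C@@H](c1cc(OCc3ccccc3)c(OC)c(OC)c1)O2 | intermediate
17 | (2R,3R)‑6‑(benzyloxy)‑2‑[3‑(benzyloxy)‑4,5‑dimethoxyphenyl]‑5‑hydroxy‑3,7‑dimethoxychroman‑4‑one | COc1cc2c(c(O)c1OCc1ccccc1)C(=O)[C@H](OC)[C@@H](c1cc(OCc3ccccc3)c(OC)c(OC)c1)O2 | intermediate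
18 | (2R,3R)‑5,6‑dihydroxy‑2‑(3‑hydroxy‑4,5‑dimethoxyphenyl)‑3,7‑dimethoxychroman‑4‑one | COc1cc2c(c(O)c1O)C(=O)[C@H](OC)[C@@H](c1cc(O)c(OC)c(OC)c1)O2 | target

**Count**

Total steps: 14. Longest linear sequence: 11 steps (steps 4–14, from 7); the ring A branch (steps 1–3) joins at step 8.

**Steps most likely to fail**

Step 11.
- The carbene may engage the aliphatic aldehyde instead of the hindered, electron‑rich ring A aldehyde. That enaminol can expel the ring A aryloxide from C2 (an internal redox isomerization) or close the other way round.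
- The amine may promote an aldol closure of the C2 enol onto the ring A aldehyde, towards a benzofuran.
- Resolution of C2 may be incomplete, or C2 may be eroded later through the enediol of the product.

Fallback with known chemistry, setting out from phenol 4 and aldehyde 8 and returning at 15:
- Ortho‑acetylation of 4 (Ac2O, BF3·OEt2, warm, Fries‑type) should give 1‑[3‑(benzyloxy)‑6‑hydroxy‑2,4‑dimethoxyphenyl]ethan‑1‑one F1.
- MOMCl with i‑Pr2NEt should give 1‑[3‑(benzyloxy)‑2,4‑dimethoxy‑6‑(methoxymethoxy)phenyl]ethan‑1‑one F2.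
- Claisen–Schmidt condensation with 8 (KOH, EtOH) should give (E)‑1‑[3‑(benzyloxy)‑2,4‑dimethoxy‑6‑(methoxymethoxy)phenyl]‑3‑[3‑(benzyloxy)‑4,5‑dimethoxyphenyl]prop‑2‑en‑1‑one F3.
- Juliá–Colonna epoxidation (poly‑L‑leucine, urea–H2O2, DBU, THF) should give [3‑(benzyloxy)‑2,4‑dimethoxy‑6‑(methoxymethoxy)phenyl]{(2R,3S)‑3‑[3‑(benzyloxy)‑4,5‑dimethoxyphenyl]oxiran‑2‑yl}methanone F4.
- HCl in MeOH–THF removes the methoxymethyl group, and the freed phenol opens the epoxide at the benzylic carbon with inversion, which gives 15.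

Step 8.
- The activated benzylic alcohol may eliminate or ionize instead of being displaced.
- Coupling may be slow next to the bulky silyloxymethyl group, so that the reduced azo reagent is alkylated instead.

Fallback, setting out from 11 and returning at 12: the hydroxyl is first turned into a leaving group and the ether is then made by phenoxide alkylation. SOCl2 with pyridine in CH2Cl2 should give rac‑{2‑[3‑(benzyloxy)‑4,5‑dimethoxyphenyl]‑2‑chloroethoxy}(tert‑butyl)dimethylsilane F5. Alkylation of 6 with F5 (Cs2CO3, DMF, 50 °C) should give 12. An ionizing pathway is harmless here because the carbon is racemic.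

Step 13.
- The Lewis acid may also remove the neighbouring C6 benzyl group or attack the chelated C3 methyl ether.
- It may open ring C at the benzylic C2–O1 bond, with epimerization on reclosure.

Fallback, setting out from 16 and returning at 18: the order is inverted so that no benzyl ether is present during the demethylation. Hydrogenolysis of 16 (H2, Pd/C, EtOAc–MeOH) should give (2R,3R)‑6‑hydroxy‑2‑(3‑hydroxy‑4,5‑dimethoxyphenyl)‑3,5,7‑trimethoxychroman‑4‑one F6. AlCl3 in MeCN at rt then removes only the methyl group peri to the carbonyl, which gives 18.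

**Further compounds**

F1 | step 11 | 1‑[3‑(benzyloxy)‑6‑hydroxy‑2,4‑dimethoxyphenyl]ethan‑1‑one | CC(=O)c1c(O)cc(OC)c(OCc2ccccc2)c1OC
F2 | step 11 | 1‑[3‑(benzyloxy)‑2,4‑dimethoxy‑6‑(methoxymethoxy)phenyl]ethan‑1‑one | CC(=O)c1c(OCOC)cc(OC)c(OCc2ccccc2)c1OC
F3 | step 11 | (E)‑1‑[3‑(benzyloxy)‑2,4‑dimethoxy‑6‑(methoxymethoxy)phenyl]‑3‑[3‑(benzyloxy)‑4,5‑dimethoxyphenyl]prop‑2‑en‑1‑one | COCOc1cc(OC)c(OCc2ccccc2)c(OC)c1C(=O)/C=C/c1cc(OCc2ccccc2)c(OC)c(OC)c1
F4 | step 11 | [3‑(benzyloxy)‑2,4‑dimethoxy‑6‑(methoxymethoxy)phenyl]{(2R,3S)‑3‑[3‑(benzyloxy)‑4,5‑dimethoxyphenyl]oxiran‑2‑yl}methanone | COCOc1cc(OC)c(OCc2ccccc2)c(OC)c1C(=O)[C@@H]1O[C@H]1c1cc(OCc2ccccc2)c(OC)c(OC)c1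
F5 | step 8 | rac‑{2‑[3‑(benzyloxy)‑4,5‑dimethoxyphenyl]‑2‑chloroethoxy}(tert‑butyl)dimethylsilane | CC(C)(C)[Si](C)(C)OCC(Cl)c1cc(OC)c(OC)c(OCc2ccccc2)c1
F6 | step 13 | (2R,3R)‑6‑hydroxy‑2‑(3‑hydroxy‑4,5‑dimethoxyphenyl)‑3,5,7‑trimethoxychroman‑4‑one | COc1cc2c(c(OC)c1O)C(=O)[C@H](OC)[C@@H](c1cc(O)c(OC)c(OC)c1)O2
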